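Atom numbers (target skeleton): enone C1(=O)–C2=C3(Me); cyclobutane C4–C5–C11–C10(Me); seven-membered ring C5–C6(Me2)–C7(O-tiglate)–C8–C9(O-senecioate)–C10. The plan rests on C4 and C11 being the two α-carbons of a C5 ketone inside the four-membered ring C4–C5–C11–C10, so the C1–C2=C3 unit can be tied across that ring.
Endgame: the C9 senecioate and the C7 carbinol come from a C7-keto-C9-ol by an Evans–Tishchenko reduction, then tigloylation and C1 oxidation. The seven-membered ring closes at C8–C7 (α-sulfonyl carbanion onto a C7 nitrile); C6 is built on the C5 ketone.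
Key disconnection C4–C3: palladium-catalysed intramolecular alkenylation of the C5 cyclobutanone enolate by a (Z)-vinyl iodide, giving a bicyclo[3.1.1]hept-2-en-6-one.
Precursor: C11–C1 by a desymmetrizing enamine aldol of a 3,3-disubstituted cyclobutanone (fixes C10 and C11). The cyclobutanone comes from a dichloroketene [2+2] on an isopropenyl dioxolane made from (R)-glycerate acetonide (C9 from the chiral pool).
Ring order: four-membered ring, then six-membered ring (key step), then seven-membered ring.

Key step: step 11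

Remark on the chemistry: in step 7 the sense of induction is assumed to follow the Houk–List model of proline-type enamine aldols, so the (R)-configured catalyst gives (R)-configured C11. C8/C9 travel as an acetonide and sulfur is introduced after steps 11 and 14, because a β-silyloxy sulfone would eliminate under their bases.

Step 1
Reactants: 1 methyl (4R)-2,2-dimethyl-1,3-dioxolane-4-carboxylate
Product: 2 (4R)-N-methoxy-N,2,2-trimethyl-1,3-dioxolane-4-carboxamide
Conditions: MeNHOMe·HCl, i-PrMgCl, THF, −20 → 0 °C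
Reagents that add atoms: N,O-dimethylhydroxylamine hydrochloride, CNOC.Cl
Why: Weinreb amide formation by acyl substitution of the ester with the chloromagnesium amide, at a temperature that should leave the α-alkoxy stereocentre (future C9) intact.

Step 2
Reactants: 2 (4R)-N-methoxy-N,2,2-trimethyl-1,3-dioxolane-4-carboxamide
Product: 3 1-[(4R)-2,2-dimethyl-1,3-dioxolan-4-yl]ethan-1-one
Conditions: MeMgBr, THF, 0 °C
Reagents that add atoms: methylmagnesium bromide, C[Mg]Br
Why: Weinreb ketone synthesis, in which the chelated tetrahedral adduct prevents a second Grignard addition.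

Step 3
Reactants: 3 1-[(4R)-2,2-dimethyl-1,3-dioxolan-4-yl]ethan-1-one
Product: 4 (4S)-2,2-dimethyl-4-(prop-1-en-2-yl)-1,3-dioxolane
Conditions: Ph3PCH3Br, KN(SiMe3)2, THF, −78 → 0 °C
Reagents that add atoms: methyltriphenylphosphonium bromide, C[P+](c1ccccc1)(c1ccccc1)c1ccccc1.[Br-]
Why: Wittig methylenation of the methyl ketone, run cold with a preformed ylide so that the α-alkoxy ketone is not enolised.

Step 4
Reactants: 4 (4S)-2,2-dimethyl-4-(prop-1-en-2-yl)-1,3-dioxolane; 5 trichloroacetyl chloride
Product: 7 2,2-dichloro-3-[(4S)-2,2-dimethyl-1,3-dioxolan-4-yl]-3-methylcyclobutan-1-one, via dichloroketene 6 (not isolated)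
Conditions: Zn–Cu couple, POCl3, Et2O, 23 °C, ultrasound
Reagents that add atoms: none
Why: Thermal [2+2] cycloaddition of dichloroketene to the 1,1-disubstituted alkene, the ketene carbonyl carbon bonding to the CH2 terminus; both epimers at the new quaternary carbon are acceptable because it is no longer stereogenic after step 5.

Step 5
Reactants: 7 2,2-dichloro-3-[(4S)-2,2-dimethyl-1,3-dioxolan-4-yl]-3-methylcyclobutan-1-one
Product: 8 3-[(4S)-2,2-dimethyl-1,3-dioxolan-4-yl]-3-methylcyclobutan-1-one
Conditions: Zn, NH4Cl, MeOH, 23 °C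
Reagents that add atoms: none
Why: Zinc-mediated reductive dechlorination of the α,α-dichloroketone under nearly neutral conditions that should spare the acetonide.

Step 6
Reactants: 9 but-2-yn-1-ol
Product: 10 but-2-ynal
Conditions: MnO2, CH2Cl2, 23 °C
Reagents that add atoms: none
Why: MnO2 oxidation of the propargylic alcohol to the ynal, which is volatile and is used as a filtered solution.

Step 7
Reactants: 8 3-[(4S)-2,2-dimethyl-1,3-dioxolan-4-yl]-3-methylcyclobutan-1-one; 10 but-2-ynal
Product: 11 (2R,3R)-3-[(4S)-2,2-dimethyl-1,3-dioxolan-4-yl]-2-[(1S)-1-hydroxybut-2-yn-1-yl]-3-methylcyclobutan-1-one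
Conditions: (R)-N-tosylpyrrolidine-2-carboxamide (20 mol%), CH2Cl2, 4 °C
Reagents that add atoms: none
Why: Desymmetrizing enamine aldol reaction: the D-proline-derived acyl sulfonamide should set C11 (R) and the anti carbinol C1 (S) through a hydrogen-bonded Houk–List-type transition state, and because the aldehyde enters trans to the dioxolanyl group only one of the two diastereotopic CH2 groups can react in that sense, which fixes C10.

Step 8
Reactants: 11 (2R,3R)-3-[(4S)-2,2-dimethyl-1,3-dioxolan-4-yl]-2-[(1S)-1-hydroxybut-2-yn-1-yl]-3-methylcyclobutan-1-one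
Product: 12 (2R,3R)-3-[(4S)-2,2-dimethyl-1,3-dioxolan-4-yl]-2-[(1S,2Z)-1-hydroxy-3-(triethylsilyl)but-2-en-1-yl]-3-methylcyclobutan-1-one
Conditions: Et3SiH, [Cp*Ru(MeCN)3]PF6 (3 mol%), CH2Cl2, 0 → 23 °C
Reagents that add atoms: triethylsilane, CC[SiH](CC)CC
Why: Ruthenium-catalysed trans-hydrosilylation (Trost) of the propargylic alcohol, in which hydrogen and silicon add anti and the free hydroxyl directs silicon to the distal carbon C3, giving the (Z)-vinylsilane.

Step 9
Reactants: 12 (2R,3R)-3-[(4S)-2,2-dimethyl-1,3-dioxolan-4-yl]-2-[(1S,2Z)-1-hydroxy-3-(triethylsilyl)but-2-en-1-yl]-3-methylcyclobutan-1-one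
Product: 13 (2R,3R)-3-[(4S)-2,2-dimethyl-1,3-dioxolan-4-yl]-2-[(1S,2Z)-1-hydroxy-3-iodobut-2-en-1-yl]-3-methylcyclobutan-1-one
Conditions: NIS, 2,6-lutidine, (CF3)2CHOH, 0 °C
Reagents that add atoms: N-iodosuccinimide, O=C1CCC(=O)N1I
Why: Iododesilylation of the vinylsilane in hexafluoroisopropanol, which proceeds with retention of alkene geometry and should give the (Z)-vinyl iodide.

Step 10
Reactants: 13 (2R,3R)-3-[(4S)-2,2-dimethyl-1,3-dioxolan-4-yl]-2-[(1S,2Z)-1-hydroxy-3-iodobut-2-en-1-yl]-3-methylcyclobutan-1-one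
Product: 14 (2R,3R)-2-[(1S,2Z)-1-(tert-butyldimethylsilyloxy)-3-iodobut-2-en-1-yl]-3-[(4S)-2,2-dimethyl-1,3-dioxolan-4-yl]-3-methylcyclobutan-1-one
Conditions: TBSOTf, 2,6-lutidine, CH2Cl2, −78 °C
Reagents that add atoms: tert-butyldimethylsilyl triflate, CC(C)(C)[Si](C)(C)OS(=O)(=O)C(F)(F)F
Why: O-silylation of the secondary allylic alcohol at −78 °C, where the ketone should not be converted into a silyl enol ether.

Step 11
Reactants: 14 (2R,3R)-2-[(1S,2Z)-1-(tert-butyldimethylsilyloxy)-3-iodobut-2-en-1-yl]-3-[(4S)-2,2-dimethyl-1,3-dioxolan-4-yl]-3-methylcyclobutan-1-one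
Product: 16 4-(tert-butyldimethylsilyloxy)-7-[(4S)-2,2-dimethyl-1,3-dioxolan-4-yl]-2,7-dimethylbicyclo[3.1.1]hept-2-en-6-one, via potassium enolate 15 (not isolated)
Conditions: KN(SiMe3)2 (1.1 equiv), THF, −78 °C; then Pd(PPh3)4 (15 mol%), −78 → 23 °C
Reagents that add atoms: none
Why: Proposed new method: KN(SiMe3)2 removes a C4 proton kinetically (the less substituted α-carbon; a C11 enolate would expel the C1 silyloxy group), zerovalent palladium inserts into the C3–I bond with retention of the Z geometry, the potassium enolate displaces iodide on divalent palladium, and C–C reductive elimination from the carbon-bound palladium enolate forms C4–C3. The closest known reaction type is the palladium-catalysed intramolecular coupling of ketone enolates with vinyl halides used to build bridged bicyclo[3.3.1]nonanones and bicyclo[3.2.1]octanones, which has not been applied to a cyclobutanone. The six-membered ring C3–C2–C1–C11–C5–C4 closes as a bridge spanning the two α-positions of the four-membered ketone, by reductive elimination from a seven-membered palladacycle. The new stereocentre C4 is controlled by the tether, since the bond can only form on the ring face that carries the C11 side chain, and because that side chain is cis to the C10 methyl group in 14 the methyl group ends up syn and the dioxolanyl group anti to the new bridge. The step needs C-alkenylation at C4 in preference to O-alkenylation, to addition of the alkenylpalladium to the strained carbonyl and to ring opening; complete enolate formation before the catalyst is added, the short three-carbon tether and the absence of any α-hydrogen in the bridged product are meant to secure this.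

Step 12
Reactants: 16 4-(tert-butyldimethylsilyloxy)-7-[(4S)-2,2-dimethyl-1,3-dioxolan-4-yl]-2,7-dimethylbicyclo[3.1.1]hept-2-en-6-one; 17 diethyl cyanomethylphosphonate
Product: 19 C5-cyanomethylidene bicycle (C5=C6H–C7N; E/Z mixture), via sodium phosphonate 18 (not isolated)
Conditions: NaH, THF, 0 → 40 °C
Reagents that add atoms: none
Why: Horner–Wadsworth–Emmons olefination of the strained, non-enolisable cyclobutanone, which the small phosphonate anion should attack from the open face next to the C1–C3 bridge; the alkene geometry is irrelevant.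

Step 13
Reactants: 19 C5-cyanomethylidene bicycle
Product: 20 saturated nitrile (C5–H syn to the C1–C3 bridge, C6H2–C7N chain anti to it and cis to the dioxolanyl group)
Conditions: Cu(OAc)2 (5 mol%), Xantphos (5 mol%), (EtO)2MeSiH, t-BuOH, toluene, 23 °C
Reagents that add atoms: none
Why: Copper hydride-catalysed conjugate reduction of the β,β-disubstituted unsaturated nitrile, a two-electron path that avoids a radical next to the four-membered ring; hydride can reach C5 only from the face of the C1–C3 bridge because the other face is covered by the dioxolanyl group on C10, which sets C5.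

Step 14
Reactants: 20 saturated nitrile
Product: 24 gem-dimethyl nitrile (C6 quaternary), via lithiated nitrile 21 (not isolated), via monomethyl nitrile 22 (not isolated), via lithiated monomethyl nitrile 23 (not isolated)
Conditions: LiN(i-Pr)2 then MeI, THF, −78 → 0 °C, two cycles in one flask
Reagents that add atoms: methyl iodide, CI
Why: Twofold α-alkylation of the nitrile anion with methyl iodide builds the quaternary carbon C6, a slim nitrile anion being suited to this crowded position.

Step 15
Reactants: 24 gem-dimethyl nitrile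
Product: 25 C8,C9-diol (C1 silyl ether retained)
Conditions: AcOH–H2O (4:1), 40 °C
Reagents that add atoms: none
Why: Acid-catalysed hydrolysis of the terminal acetonide, which should be faster than cleavage of the hindered secondary silyl ether.

Step 16
Reactants: 25 C8,C9-diol
Product: 26 C8 phenyl sulfide with free C9 hydroxyl
Conditions: PhSSPh, PBu3, THF, 23 °C
Reagents that add atoms: diphenyl disulfide, c1ccc(SSc2ccccc2)cc1
Why: Hata thioetherification, in which the alkoxyphosphonium salt forms only at the primary hydroxyl and is displaced by thiolate in an SN2 reaction.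

Step 17
Reactants: 26 C8 phenyl sulfide
Product: 27 C8 phenyl sulfone with free C9 hydroxyl
Conditions: 30% H2O2, (NH4)6Mo7O24·4H2O (10 mol%), EtOH, 0 → 23 °C
Reagents that add atoms: hydrogen peroxide, OO
Why: Molybdate-catalysed oxidation of the sulfide to the sulfone, which should not epoxidise the trisubstituted alkene.

Step 18
Reactants: 27 C8 phenyl sulfone
Product: 30 tricyclic β-keto sulfone (C7 ketone; C8 sulfonyl epimers; C9 hydroxyl), via dilithiated hydroxy sulfone 28 (not isolated), via cyclic enaminosulfone 29 (not isolated)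
Conditions: LiN(i-Pr)2 (2.3 equiv), THF, −78 → 0 °C; then aq. (CO2H)2, THF, 23 °C
Reagents that add atoms: water, O
Why: Thorpe-type addition of the α-sulfonyl carbanion (as the O,C-dianion, which cannot lose the C9 oxygen by β-elimination) to the non-enolisable nitrile closes the seven-membered ring by 7-exo-dig attack of C8 on C7, the two chains being held on the same face of the cyclobutane, and mild acid then hydrolyses the enaminosulfone to the ketone.

Step 19
Reactants: 30 tricyclic β-keto sulfone
Product: 31 tricyclic (9R)-9-hydroxy-7-ketone (C1 silyl ether)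
Conditions: SmI2, THF–MeOH, −78 °C
Reagents that add atoms: none
Why: Reductive desulfonylation of the β-keto sulfone by electron transfer from divalent samarium, with protonation of the samarium enolate by methanol at −78 °C before the β-hydroxyl can be lost.

Step 20
Reactants: 31 tricyclic (9R)-9-hydroxy-7-ketone; 32 3-methylbut-2-enal
Product: 33 (7R,9R)-7-hydroxy-9-(3-methylbut-2-enoyloxy) tricycle (C1 silyl ether)
Conditions: SmI2 (30 mol%), THF, −10 °C
Reagents that add atoms: none
Why: Evans–Tishchenko reduction, in which the samarium-bound hemiacetal of the C9 hydroxyl and the aldehyde delivers its hydride intramolecularly to C7 on the face of the C9 oxygen, giving the trans (1,3-anti) C7 alcohol and leaving the oxidised aldehyde as the C9 senecioate.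

Step 21
Reactants: 33 (7R,9R)-7-hydroxy-9-(3-methylbut-2-enoyloxy) tricycle; 34 (E)-2-methylbut-2-enoyl chloride (tigloyl chloride)
Product: 35 C7 tiglate C9 senecioate (C1 silyl ether)
Conditions: DMAP, pyridine, CH2Cl2, 0 → 40 °C
Reagents that add atoms: none
Why: DMAP-catalysed acylation of the hindered C7 alcohol with the acid chloride, the (E) geometry of the tigloyl group being the stable one.

Step 22
Reactants: 35 C7 tiglate C9 senecioate
Product: 36 C1 allylic alcohol diester
Conditions: HF·pyridine, pyridine, THF, 0 → 23 °C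
Reagents that add atoms: none
Why: Fluoride-mediated cleavage of the silyl ether under buffered conditions that should not touch the two enoate esters.

Step 23
Reactants: 36 C1 allylic alcohol diester
Product: 37 target CNP0257816.1
Conditions: MnO2, CH2Cl2, 23 °C
Reagents that add atoms: none
Why: MnO2 oxidation of the allylic alcohol to the enone under neutral conditions, as in the oxidation of verbenol to verbenone.

Compound list
1 | methyl (4R)-2,2-dimethyl-1,3-dioxolane-4-carboxylate | COC(=O)[C@H]1COC(C)(C)O1 | starting material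
2 | (4R)-N-methoxy-N,2,2-trimethyl-1,3-dioxolane-4-carboxamide | CON(C)C(=O)[C@H]1COC(C)(C)O1 | intermediate
3 | 1-[(4R)-2,2-dimethyl-1,3-dioxolan-4-yl]ethan-1-one | CC(=O)[C@H]1COC(C)(C)O1 | intermediate
4 | (4S)-2,2-dimethyl-4-(prop-1-en-2-yl)-1,3-dioxolane | C=C(C)[C@H]1COC(C)(C)O1 | intermediate
5 | trichloroacetyl chloride | ClC(=O)C(Cl)(Cl)Cl | starting material
6 | dichloroketene | ClC(Cl)=C=O | intermediate
7 | 2,2-dichloro-3-[(4S)-2,2-dimethyl-1,3-dioxolan-4-yl]-3-methylcyclobutan-1-one (both C3 epimers) | O=C1CC(C)([C@H]2COC(C)(C)O2)C1(Cl)Cl | intermediate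
8 | 3-[(4S)-2,2-dimethyl-1,3-dioxolan-4-yl]-3-methylcyclobutan-1-one | O=C1CC(C)([C@H]2COC(C)(C)O2)C1 | intermediate
9 | but-2-yn-1-ol | CC#CCO | starting material
10 | but-2-ynal | CC#CC=O | intermediate
11 | (2R,3R)-3-[(4S)-2,2-dimethyl-1,3-dioxolan-4-yl]-2-[(1S)-1-hydroxybut-2-yn-1-yl]-3-methylcyclobutan-1-one (side chain cis to the ring methyl, anti aldol) | O=C1C[C@@](C)([C@H]2COC(C)(C)O2)[C@@H]1[C@H](O)C#CC | intermediate
12 | (2R,3R)-3-[(4S)-2,2-dimethyl-1,3-dioxolan-4-yl]-2-[(1S,2Z)-1-hydroxy-3-(triethylsilyl)but-2-en-1-yl]-3-methylcyclobutan-1-one | O=C1C[C@@](C)([C@H]2COC(C)(C)O2)[C@@H]1[C@H](O)/C=C(/C)[Si](CC)(CC)CC | intermediate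
13 | (2R,3R)-3-[(4S)-2,2-dimethyl-1,3-dioxolan-4-yl]-2-[(1S,2Z)-1-hydroxy-3-iodobut-2-en-1-yl]-3-methylcyclobutan-1-one | O=C1C[C@@](C)([C@H]2COC(C)(C)O2)[C@@H]1[C@H](O)/C=C(/C)I | intermediate
14 | (2R,3R)-2-[(1S,2Z)-1-(tert-butyldimethylsilyloxy)-3-iodobut-2-en-1-yl]-3-[(4S)-2,2-dimethyl-1,3-dioxolan-4-yl]-3-methylcyclobutan-1-one (key-step precursor) | O=C1C[C@@](C)([C@H]2COC(C)(C)O2)[C@@H]1[C@H](O[Si](C)(C)C(C)(C)C)/C=C(/C)I | intermediate
15 | potassium enolate of 14 (C5–O(−), C5=C4) | [K+].[O-]C1=C[C@@](C)([C@H]2COC(C)(C)O2)[C@@H]1[C@H](O[Si](C)(C)C(C)(C)C)/C=C(/C)I | intermediate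
16 | 4-(tert-butyldimethylsilyloxy)-7-[(4S)-2,2-dimethyl-1,3-dioxolan-4-yl]-2,7-dimethylbicyclo[3.1.1]hept-2-en-6-one (C5 ketone; C10 methyl syn and dioxolanyl anti to the C1–C3 bridge; C1 silyloxy on the C10 side) | O=C1[C@@H]2C(C)=C[C@@H](O[Si](C)(C)C(C)(C)C)[C@H]1[C@]2(C)[C@H]3COC(C)(C)O3 | intermediate
17 | diethyl cyanomethylphosphonate | CCOP(=O)(OCC)CC#N | starting material
18 | sodium salt of diethyl cyanomethylphosphonate | [Na+].CCOP(=O)(OCC)[CH-]C#N | intermediate
19 | C5-cyanomethylidene derivative of 16 (C5=C6H–C7N, E/Z mixture) | N#CC=C1[C@@H]2C(C)=C[C@@H](O[Si](C)(C)C(C)(C)C)[C@H]1[C@]2(C)[C@H]3COC(C)(C)O3 | intermediate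
20 | saturated nitrile (C5–H syn to the C1–C3 bridge; C6H2–C7N anti) | N#CC[C@H]1[C@@H]2C(C)=C[C@@H](O[Si](C)(C)C(C)(C)C)[C@H]1[C@]2(C)[C@H]3COC(C)(C)O3 | intermediate
21 | lithiated nitrile 20 (lithium keteniminate) | [Li+].[N-]=C=C[C@H]1[C@@H]2C(C)=C[C@@H](O[Si](C)(C)C(C)(C)C)[C@H]1[C@]2(C)[C@H]3COC(C)(C)O3 | intermediate
22 | monomethyl nitrile (C6 epimers) | N#CC(C)[C@H]1[C@@H]2C(C)=C[C@@H](O[Si](C)(C)C(C)(C)C)[C@H]1[C@]2(C)[C@H]3COC(C)(C)O3 | intermediate
23 | lithiated monomethyl nitrile | [Li+].[N-]=C=C(C)[C@H]1[C@@H]2C(C)=C[C@@H](O[Si](C)(C)C(C)(C)C)[C@H]1[C@]2(C)[C@H]3COC(C)(C)O3 | intermediate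
24 | gem-dimethyl nitrile (C6 quaternary, C7 nitrile) | N#CC(C)(C)[C@H]1[C@@H]2C(C)=C[C@@H](O[Si](C)(C)C(C)(C)C)[C@H]1[C@]2(C)[C@H]3COC(C)(C)O3 | intermediate
25 | C8,C9-diol of 24 | N#CC(C)(C)[C@H]1[C@@H]2C(C)=C[C@@H](O[Si](C)(C)C(C)(C)C)[C@H]1[C@]2(C)[C@H](O)CO | intermediate
26 | C8 phenyl sulfide, C9 alcohol | N#CC(C)(C)[C@H]1[C@@H]2C(C)=C[C@@H](O[Si](C)(C)C(C)(C)C)[C@H]1[C@]2(C)[C@H](O)CSc3ccccc3 | intermediate
27 | C8 phenyl sulfone, C9 alcohol | N#CC(C)(C)[C@H]1[C@@H]2C(C)=C[C@@H](O[Si](C)(C)C(C)(C)C)[C@H]1[C@]2(C)[C@H](O)CS(=O)(=O)c3ccccc3 | intermediate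
28 | dilithiated hydroxy sulfone (C9 alkoxide, C8 carbanion) | [Li+].[Li+].N#CC(C)(C)[C@H]1[C@@H]2C(C)=C[C@@H](O[Si](C)(C)C(C)(C)C)[C@H]1[C@]2(C)[C@H]([O-])[CH-]S(=O)(=O)c3ccccc3 | intermediate
29 | cyclic enaminosulfone (C7 amino, C7=C8, C8 sulfonyl) | NC1=C(S(=O)(=O)c4ccccc4)[C@@H](O)[C@@]2(C)[C@@H]3[C@H](O[Si](C)(C)C(C)(C)C)C=C(C)[C@H]2[C@@H]3C1(C)C | intermediate
30 | tricyclic β-keto sulfone (C7 ketone, C8 sulfonyl epimers, C9 hydroxyl, C1 silyl ether) | O=C1C(S(=O)(=O)c4ccccc4)[C@@H](O)[C@@]2(C)[C@@H]3[C@H](O[Si](C)(C)C(C)(C)C)C=C(C)[C@H]2[C@@H]3C1(C)C | intermediate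
31 | tricyclic (9R)-9-hydroxy-7-ketone, C1 silyl ether | O=C1C[C@@H](O)[C@@]2(C)[C@@H]3[C@H](O[Si](C)(C)C(C)(C)C)C=C(C)[C@H]2[C@@H]3C1(C)C | intermediate
32 | 3-methylbut-2-enal | CC(C)=CC=O | starting material
33 | (7R,9R)-7-hydroxy-9-(3-methylbut-2-enoyloxy) tricycle, C1 silyl ether | O[C@@H]1C[C@@H](OC(=O)C=C(C)C)[C@@]2(C)[C@@H]3[C@H](O[Si](C)(C)C(C)(C)C)C=C(C)[C@H]2[C@@H]3C1(C)C | intermediate
34 | (E)-2-methylbut-2-enoyl chloride (tigloyl chloride) | C/C=C(\C)C(=O)Cl | starting material
35 | (7R)-tiglate (9R)-senecioate, C1 silyl ether | C/C=C(\C)C(=O)O[C@@H]1C[C@@H](OC(=O)C=C(C)C)[C@@]2(C)[C@@H]3[C@H](O[Si](C)(C)C(C)(C)C)C=C(C)[C@H]2[C@@H]3C1(C)C | intermediate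
36 | (7R)-tiglate (9R)-senecioate, C1 allylic alcohol | C/C=C(\C)C(=O)O[C@@H]1C[C@@H](OC(=O)C=C(C)C)[C@@]2(C)[C@@H]3[C@H](O)C=C(C)[C@H]2[C@@H]3C1(C)C | intermediate
37 | CNP0257816.1: tricyclic C1 enone with C3, C10 and C6 (two) methyl groups, (7R)-O-tiglate and (9R)-O-senecioate | C/C=C(\C)C(=O)O[C@@H]1C[C@@H](OC(=O)C=C(C)C)[C@@]2(C)[C@@H]3C(=O)C=C(C)[C@H]2[C@@H]3C1(C)C | target

Total step count: 23. Longest linear sequence: 22 steps (steps 1–5 and 7–23; step 6 is a one-step side branch).

Steps most likely to fail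

Step 11 (proposed new method). The alkenylpalladium may add to the strained carbonyl and open the ring, reductive elimination may occur at oxygen, or the enolate may equilibrate to C11 and lose the C1 silyloxy group. The fallback closes the same ring from the alkyne by a gold-catalysed Conia-ene-type cyclisation, a known reaction of silyl enol ethers with alkynes. It sets out from 11. Silylation with TBSOTf and 2,6-lutidine at −78 °C should give the alkynyl silyl ether F1. Kinetic enolisation at C4 with KN(SiMe3)2 in the presence of Et3SiCl should give the triethylsilyl enol ether F2. Ph3PAuCl/AgSbF6 (5 mol% each) in CH2Cl2–H2O then activates the alkyne with monovalent gold. C4 attacks C3 anti to gold in the 6-endo-dig mode, since attack at C2 would require a bicyclo[2.1.1]hexane. Protodeauration at C2 and loss of the silyl group give 16, where the route is rejoined; steps 8 to 10 are then not needed.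

Step 7. The amine catalyst may be consumed by conjugate addition to the ynal, enamine formation next to the quaternary carbon may be slow, and discrimination between the two CH2 groups may be poor. The fallback separates group selection from C–C bond formation and sets out from 8. Deprotonation with a chiral lithium amide, C2-symmetric LiN[CH(Me)Ph]2 with LiCl in THF at −100 °C and Et3SiCl present, should give the silyl enol ether F3. The enantiomer of the base that removes the proton of the future C11 is chosen in a test run. A Mukaiyama aldol addition of F3 to 10 (BF3·OEt2, CH2Cl2, −78 °C) on the face opposite the dioxolanyl group then returns to 11. The C1 epimer formed alongside is separated.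

Step 18. The C9 alkoxide may attack the nitrile, the cyclisation may stay incomplete, and the β-hydroxy β-keto sulfone may dehydrate or cleave by retro-aldol reaction during hydrolysis of the enaminosulfone. The fallback replaces the nitrile by an aldehyde and protects C9; it sets out from 27. TESOTf and 2,6-lutidine should give the C9 triethylsilyl ether F4. Reduction with i-Bu2AlH in toluene at −78 °C and mild aqueous acid give the neopentyl aldehyde F5. LiN(i-Pr)2 at −78 °C generates the α-sulfonyl carbanion, which should add to the non-enolisable aldehyde faster than it expels the silyloxy group, giving the cyclic β-hydroxy sulfone F6. Dess–Martin periodinane oxidises F6 to the β-keto sulfone F7. PPTS in methanol removes the triethylsilyl group selectively and returns to 30.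

Further compounds
F1 | step 11 | alkynyl tert-butyldimethylsilyl ether of 11 | O=C1C[C@@](C)([C@H]2COC(C)(C)O2)[C@@H]1[C@H](O[Si](C)(C)C(C)(C)C)C#CC
F2 | step 11 | C4 triethylsilyl enol ether of F1 (C5–OSiEt3, C5=C4) | CC[Si](CC)(CC)OC1=C[C@@](C)([C@H]2COC(C)(C)O2)[C@@H]1[C@H](O[Si](C)(C)C(C)(C)C)C#CC
F3 | step 7 | triethylsilyl enol ether of 8 (enol carbon is the future C11) | CC[Si](CC)(CC)OC1=C[C@](C)([C@H]2COC(C)(C)O2)C1
F4 | step 18 | C9 triethylsilyl ether of 27 | N#CC(C)(C)[C@H]1[C@@H]2C(C)=C[C@@H](O[Si](C)(C)C(C)(C)C)[C@H]1[C@]2(C)[C@H](O[Si](CC)(CC)CC)CS(=O)(=O)c3ccccc3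
F5 | step 18 | C7 aldehyde (C9 triethylsilyl ether, C8 sulfone) | O=CC(C)(C)[C@H]1[C@@H]2C(C)=C[C@@H](O[Si](C)(C)C(C)(C)C)[C@H]1[C@]2(C)[C@H](O[Si](CC)(CC)CC)CS(=O)(=O)c3ccccc3
F6 | step 18 | cyclic β-hydroxy sulfone (C7 and C8 epimers, C9 triethylsilyl ether) | OC1C(S(=O)(=O)c4ccccc4)[C@@H](O[Si](CC)(CC)CC)[C@@]2(C)[C@@H]3[C@H](O[Si](C)(C)C(C)(C)C)C=C(C)[C@H]2[C@@H]3C1(C)C
F7 | step 18 | cyclic β-keto sulfone (C9 triethylsilyl ether) | O=C1C(S(=O)(=O)c4ccccc4)[C@@H](O[Si](CC)(CC)CC)[C@@]2(C)[C@@H]3[C@H](O[Si](C)(C)C(C)(C)C)C=C(C)[C@H]2[C@@H]3C1(C)C
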